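**Strategy**

1. Cuts, in retrosynthetic order: the ten aryl O–CH3 bonds; the aryl–vinyl bond of the E-stilbene (Heck), which separates a core styrene from a 4-bromo-trans-2,3-diaryl-2,3-dihydrobenzofuran; the vinyl group back to a methyl ester.
2. In the core: the two methine C–H bonds of the cycloheptane (syn-hydrogenation), then the C=C between those carbons (McMurry) back to a bis(diaryl ketone); its two aryl–C(=O) bonds (carbonylative Suzuki at benzofuran C4, Friedel–Crafts on the resorcinol ring) return the same bromodihydrobenzofuran, which is cut at C2–C3 (rhodium carbene C–H insertion) to a 2-(benzyloxy)benzophenone.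
3. Enabling feature: the seven-membered ring consists of C3, C3a and C4 of one dihydrobenzofuran, two adjacent carbons of the resorcinol ring on C3, and two neighbouring CH(aryl) carbons with cis hydrogens (Ca, carrying 4-hydroxyphenyl and bonded to the resorcinol ring; Cb, carrying the 2-hydroxy-5-styrylphenyl group and bonded to C4). Each methine is thus a masked diaryl ketone and the Ca–Cb bond a masked ring-locked cis alkene.
4. Ring order forward: dihydrofuran ring (C2–C3 bond), then the seven-membered ring (Ca=Cb), then attachment of the second dihydrobenzofuran through the stilbene.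
5. Stereochemistry: C3 from the chiral dirhodium carboxylate in the C–H insertion, C2 by acid equilibration to trans; the bromide made this way enters twice and so accounts for four of the six centres; Ca and Cb arise together by syn addition of H2 to the face of the ring alkene anti to H-3.

Key step: step 10

Assumption: the S antipode of Rh2(PTAD)4 is taken to give the 3S insertion product; if the sense of induction is the reverse, the R antipode is used and nothing else changes.

Locants used in names: the dihydrobenzofuran is numbered O1, C2, C3, C3a, C4 to C7, C7a; Ca and Cb are the seven-ring carbons defined above.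

**Route**

Step 1
Reactants: 1 1-bromo-3,5-dimethoxybenzene; 2 2-bromo-4,6-dimethoxybenzaldehyde
Product: 4 racemic (2-bromo-4,6-dimethoxyphenyl)(3,5-dimethoxyphenyl)methanol, via arylmagnesium bromide 3 (not isolated)
Conditions: 1, Mg, I2 (cat.), THF, reflux; then 2, THF, 0 °C to rt; sat. aq. NH4Cl
Reagents that add atoms: none
Why: Grignard addition of the aryl nucleophile to the aldehyde carbonyl is far faster than halogen–magnesium exchange at the aryl bromide of 2, so the diaryl carbinol should form cleanly, and its stereocentre is of no consequence because step 2 removes it.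

Step 2
Reactants: 4 racemic (2-bromo-4,6-dimethoxyphenyl)(3,5-dimethoxyphenyl)methanol
Product: 5 (2-bromo-4,6-dimethoxyphenyl)(3,5-dimethoxyphenyl)methanone
Conditions: Dess–Martin periodinane, CH2Cl2, 0 °C to rt
Reagents that add atoms: none
Why: Dess–Martin oxidation converts the doubly benzylic secondary alcohol into the benzophenone under neutral conditions that tolerate the two ortho substituents, the aryl bromide and the methyl ethers.

Step 3
Reactants: 5 (2-bromo-4,6-dimethoxyphenyl)(3,5-dimethoxyphenyl)methanone
Product: 6 (2-bromo-6-hydroxy-4-methoxyphenyl)(3,5-dimethoxyphenyl)methanone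
Conditions: BCl3 (1.2 equiv), CH2Cl2, −78 to 0 °C; then H2O
Reagents that add atoms: none
Why: Chelation-directed Lewis acid ether cleavage: BCl3 bound to the ketone oxygen forms a six-membered chelate with the ortho methoxy group only, so that methyl group alone should be lost as chloromethane while the para methoxy group and the two meta methoxy groups of the other ring remain.

Step 4
Reactants: 6 (2-bromo-6-hydroxy-4-methoxyphenyl)(3,5-dimethoxyphenyl)methanone; 7 4-methoxybenzyl chloride
Product: 8 {2-bromo-4-methoxy-6-[(4-methoxybenzyl)oxy]phenyl}(3,5-dimethoxyphenyl)methanone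
Conditions: K2CO3, n-Bu4NI (cat.), DMF, 60 °C
Reagents that add atoms: none
Why: Williamson ether synthesis on the phenoxide with a reactive benzylic chloride installs the O–CH2–aryl unit whose benzylic C–H bond is needed for the insertion in step 6.

Step 5
Reactants: 8 {2-bromo-4-methoxy-6-[(4-methoxybenzyl)oxy]phenyl}(3,5-dimethoxyphenyl)methanone
Product: 9 hydrazone of ketone 8 (either C=N isomer)
Conditions: N2H4·H2O (excess), AcOH (cat.), EtOH, 90 °C (sealed tube)
Reagents that add atoms: hydrazine, NN
Why: Acid-catalysed condensation of the ketone with excess hydrazine (hydrazone formation) should proceed at elevated temperature despite the two ortho substituents, the excess suppressing azine formation and the electron-rich bromoarene resisting nucleophilic aromatic substitution.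

Step 6
Reactants: 9 hydrazone of ketone 8
Product: 11 (2R,3S)-4-bromo-3-(3,5-dimethoxyphenyl)-6-methoxy-2-(4-methoxyphenyl)-2,3-dihydrobenzofuran (cis), via diaryldiazomethane 10 (not isolated)
Conditions: MnO2, CH2Cl2, 0 °C, filter; then Rh2(S-PTAD)4 (1 mol %), CH2Cl2, 0 °C
Reagents that add atoms: none
Why: Oxidation of the hydrazone gives the diaryldiazomethane, and its dirhodium carbene undergoes intramolecular 1,5 C–H insertion into the ether CH2 (enantioselective donor/donor carbene C–H insertion, an established entry to cis-2,3-diaryl-2,3-dihydrobenzofurans), in which the chiral carboxylate ligands choose the face of the carbene and so set C3 as S while the compact concerted transition state places the two aryl groups cis (C2 R).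

Step 7
Reactants: 11 (2R,3S)-4-bromo-3-(3,5-dimethoxyphenyl)-6-methoxy-2-(4-methoxyphenyl)-2,3-dihydrobenzofuran
Product: 12 (2S,3S)-4-bromo-3-(3,5-dimethoxyphenyl)-6-methoxy-2-(4-methoxyphenyl)-2,3-dihydrobenzofuran (trans)
Conditions: TFA, CH2Cl2, 0 °C to rt
Reagents that add atoms: none
Why: Acid-mediated epimerisation: reversible heterolysis of the C2–O bond gives a 4-methoxybenzyl cation paired with the phenol, which recloses to the thermodynamically favoured trans isomer while C3 is never touched, so the 2S,3S compound should result.

Step 8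
Reactants: 12 (2S,3S)-4-bromo-3-(3,5-dimethoxyphenyl)-6-methoxy-2-(4-methoxyphenyl)-2,3-dihydrobenzofuran; 13 4-methoxybenzoyl chloride
Product: 14 {2-[(2S,3S)-4-bromo-6-methoxy-2-(4-methoxyphenyl)-2,3-dihydrobenzofuran-3-yl]-4,6-dimethoxyphenyl}(4-methoxyphenyl)methanone
Conditions: SnCl4 (1.5 equiv), CH2Cl2, −40 to 0 °C; then ice-water
Reagents that add atoms: none
Why: Friedel–Crafts acylation should take place on the 3,5-dimethoxyphenyl ring, the most electron-rich arene (the benzofuran ring is deactivated by bromine and the anisyl ring has only one donor), and there at either of the two equivalent carbons that are para to one methoxy group and ortho to the other and to C3, the usual site for 5-alkylresorcinol dimethyl ethers, while any ionisation at C2 by the Lewis acid can only return the trans isomer.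

Step 9
Reactants: 14 bromo diaryl ketone from step 8; 15 [2-methoxy-5-(methoxycarbonyl)phenyl]boronic acid
Product: 16 methyl 3-{(2S,3S)-3-[3,5-dimethoxy-2-(4-methoxybenzoyl)phenyl]-6-methoxy-2-(4-methoxyphenyl)-2,3-dihydrobenzofuran-4-carbonyl}-4-methoxybenzoate
Conditions: Pd(OAc)2 (3 mol %), n-BuP(1-adamantyl)2 (9 mol %), CO (5 bar), K2CO3, toluene, 100 °C
Reagents that add atoms: carbon monoxide, [C-]#[O+]
Why: Carbonylative Suzuki–Miyaura coupling: oxidative addition at the C4–Br bond, CO insertion into the aryl–palladium bond and transmetalation with the boronic acid followed by reductive elimination give the diaryl ketone, the bulky electron-rich phosphine being chosen so that the hindered, electron-rich bromide reacts and acyl formation outruns direct aryl–aryl coupling.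

Step 10
Reactants: 16 bis(diaryl ketone) from step 9
Product: 18 (2S,3S)-tetraaryl cycloheptene with the Ca=Cb ring alkene (Ca bearing 4-methoxyphenyl, Cb bearing 2-methoxy-5-(methoxycarbonyl)phenyl), via titanium pinacolate 17 (not isolated)
Conditions: TiCl4, Zn dust, pyridine, THF, reflux (reagent pre-formed); 16 added slowly at high dilution
Reagents that add atoms: none
Why: Zerovalent titanium generated from TiCl4 and Zn transfers one electron to each diaryl ketone, the two titanium-bound ketyls combine carbon to carbon to the cyclic titanium pinacolate 17, and loss of both oxygens to titanium at reflux leaves the C=C bond (intramolecular McMurry coupling, the known route from bis(diaryl ketones) to ring-embedded tetraarylethylenes). The only ring closed is the seven-membered carbocycle, formed by ketyl–ketyl radical recombination between the carbonyl carbon on the resorcinol ring (ortho to its bond to C3) and the carbonyl carbon on benzofuran C4. No stereocentre is created: the ring admits only the cis alkene, and C2 and C3 are not involved. The step needs the two ketones of one molecule to couple in preference to coupling between molecules, to attack on the aryl ester and to acid-type Friedel–Crafts closure; the first is secured by slow addition at high dilution and by the scaffold, which holds the two carbonyl groups on neighbouring positions, the second by the far easier reduction of diaryl ketones than of an ester, and the third by pyridine, which buffers the Lewis-acidic titanium chlorides so that neither the C2–O bond ionises nor a benzylic cation appears on the carbon attached to C4.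

Step 11
Reactants: 18 tetraaryl cycloheptene
Product: 19 (2S,3S,CaS,CbS)-cycloheptane methyl ester (Ca–H and Cb–H cis to each other, trans to H-3)
Conditions: H2 (50 bar), 10% Pd/C, EtOAc, 50 °C
Reagents that add atoms: none
Why: Heterogeneous catalytic hydrogenation adds both hydrogens to the same face (syn addition), and the face of the ring alkene anti to H-3 is the open one because H-3 and, farther out, the C2 aryl group project over the other face of the boat-shaped ring, so Ca and Cb should both become S with their hydrogens cis to each other and trans to H-3; pressure is applied because the alkene carries four aryl groups, and a neutral solvent is used to protect the benzylic C2–O bond.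

Step 12
Reactants: 19 cycloheptane methyl ester
Product: 20 benzylic alcohol (CH2OH in place of CO2CH3 of 19)
Conditions: LiAlH4, THF, 0 °C; then H2O
Reagents that add atoms: none
Why: Hydride reduction (LiAlH4) of the aryl methyl ester, the only carbonyl group left, gives the benzylic alcohol without touching the ethers or the four stereocentres.

Step 13
Reactants: 20 benzylic alcohol
Product: 21 aryl aldehyde (CHO in place of CH2OH of 20)
Conditions: MnO2, CH2Cl2, rt
Reagents that add atoms: none
Why: MnO2 oxidation is selective for the primary benzylic alcohol and stops at the aldehyde.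

Step 14
Reactants: 21 aryl aldehyde
Product: 22 core styrene (CH=CH2 in place of CHO of 21)
Conditions: Ph3PCH3Br, KOt-Bu, THF, 0 °C to rt
Reagents that add atoms: methyltriphenylphosphonium bromide, C[P+](c1ccccc1)(c1ccccc1)c1ccccc1.[Br-]
Why: Wittig methylenation of the non-enolisable aryl aldehyde with the unstabilised ylide gives the styrene, the triaryl methine hydrogens being far too weakly acidic to be disturbed by the ylide.

Step 15
Reactants: 22 core styrene; 12 (2S,3S)-4-bromo-3-(3,5-dimethoxyphenyl)-6-methoxy-2-(4-methoxyphenyl)-2,3-dihydrobenzofuran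
Product: 23 decamethyl ether of the target (E-stilbene)
Conditions: Pd2(dba)3 (2.5 mol %), P(t-Bu)3·HBF4 (10 mol %), Cs2CO3, 1,4-dioxane, 100 °C
Reagents that add atoms: none
Why: Mizoroki–Heck reaction: the arylpalladium species from the C4–Br bond of 12 adds to the unsubstituted terminus of the styrene and syn β-hydride elimination gives the E-stilbene, the bulky trialkylphosphine being suited to a hindered, electron-rich aryl bromide.

Step 16
Reactants: 23 decamethyl ether
Product: 24 target decaphenol CNP0266373.2
Conditions: BBr3 (excess), CH2Cl2, −78 to 0 °C; then ice-water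
Reagents that add atoms: none
Why: Lewis acid ether cleavage with BBr3 removes all ten methyl groups as bromomethane, the low temperature and cold quench limiting protonation of the stilbene, while any reversible opening of a dihydrofuran C2–O bond recloses to the trans isomer already present.

**Compound list**

1 | 1-bromo-3,5-dimethoxybenzene | COc1cc(Br)cc(OC)c1 | starting material
2 | 2-bromo-4,6-dimethoxybenzaldehyde | COc1cc(Br)c(C=O)c(OC)c1 | starting material
3 | 3,5-dimethoxyphenylmagnesium bromide | COc1cc([Mg]Br)cc(OC)c1 | intermediate (not isolated)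
4 | racemic (2-bromo-4,6-dimethoxyphenyl)(3,5-dimethoxyphenyl)methanol | COc1cc(OC)cc(c1)C(O)c1c(Br)cc(OC)cc1OC | intermediate
5 | (2-bromo-4,6-dimethoxyphenyl)(3,5-dimethoxyphenyl)methanone | COc1cc(OC)cc(c1)C(=O)c1c(Br)cc(OC)cc1OC | intermediate
6 | (2-bromo-6-hydroxy-4-methoxyphenyl)(3,5-dimethoxyphenyl)methanone | COc1cc(O)c(C(=O)c2cc(OC)cc(OC)c2)c(Br)c1 | intermediate
7 | 4-methoxybenzyl chloride | COc1ccc(CCl)cc1 | starting material
8 | {2-bromo-4-methoxy-6-[(4-methoxybenzyl)oxy]phenyl}(3,5-dimethoxyphenyl)methanone | COc1ccc(COc2cc(OC)cc(Br)c2C(=O)c2cc(OC)cc(OC)c2)cc1 | intermediate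
9 | hydrazone of ketone 8 (C=N geometry not defined, both isomers serve) | COc1ccc(COc2cc(OC)cc(Br)c2C(=NN)c2cc(OC)cc(OC)c2)cc1 | intermediate
10 | 1-bromo-2-[diazo(3,5-dimethoxyphenyl)methyl]-5-methoxy-3-[(4-methoxybenzyl)oxy]benzene | COc1ccc(COc2cc(OC)cc(Br)c2C(=[N+]=[N-])c2cc(OC)cc(OC)c2)cc1 | intermediate (not isolated)
11 | (2R,3S)-4-bromo-3-(3,5-dimethoxyphenyl)-6-methoxy-2-(4-methoxyphenyl)-2,3-dihydrobenzofuran (cis) | Brc1cc(OC)cc2c1[C@H](c1cc(OC)cc(OC)c1)[C@H](c1ccc(OC)cc1)O2 | intermediate
12 | (2S,3S)-4-bromo-3-(3,5-dimethoxyphenyl)-6-methoxy-2-(4-methoxyphenyl)-2,3-dihydrobenzofuran (trans) | Brc1cc(OC)cc2c1[C@H](c1cc(OC)cc(OC)c1)[C@@H](c1ccc(OC)cc1)O2 | intermediate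
13 | 4-methoxybenzoyl chloride | COc1ccc(C(=O)Cl)cc1 | starting material
14 | {2-[(2S,3S)-4-bromo-6-methoxy-2-(4-methoxyphenyl)-2,3-dihydrobenzofuran-3-yl]-4,6-dimethoxyphenyl}(4-methoxyphenyl)methanone | COc1ccc(cc1)C(=O)c1c(OC)cc(OC)cc1[C@H]1c2c(cc(OC)cc2Br)O[C@@H]1c1ccc(OC)cc1 | intermediate
15 | [2-methoxy-5-(methoxycarbonyl)phenyl]boronic acid | COC(=O)c1ccc(OC)c(B(O)O)c1 | starting material
16 | methyl 3-{(2S,3S)-3-[3,5-dimethoxy-2-(4-methoxybenzoyl)phenyl]-6-methoxy-2-(4-methoxyphenyl)-2,3-dihydrobenzofuran-4-carbonyl}-4-methoxybenzoate | COc1ccc(cc1)C(=O)c1c(OC)cc(OC)cc1[C@H]1c2c(cc(OC)cc2C(=O)c2cc(C(=O)OC)ccc2OC)O[C@@H]1c1ccc(OC)cc1 | intermediate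
17 | cyclic titanium 1,2-diolate of the Ca–Cb pinacol (idealised as the monomer; configuration at the two C–O carbons not defined, both are lost) | COc1ccc(cc1)C14O[Ti]OC4(c2cc(C(=O)OC)ccc2OC)c2cc(OC)cc3c2[C@H](c2cc(OC)cc(OC)c21)[C@@H](c1ccc(OC)cc1)O3 | intermediate (not isolated)
18 | (2S,3S)-cycloheptene: C3, C3a, C4 of the 6-methoxy-2-(4-methoxyphenyl)dihydrobenzofuran and two adjacent carbons of a dimethoxybenzene ring bridged by Ca=Cb; Ca carries 4-methoxyphenyl, Cb carries 2-methoxy-5-(methoxycarbonyl)phenyl | COc1ccc(cc1)C1=C(c2cc(C(=O)OC)ccc2OC)c2cc(OC)cc3c2[C@H](c2cc(OC)cc(OC)c21)[C@@H](c1ccc(OC)cc1)O3 | intermediate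
19 | (2S,3S,CaS,CbS)-cycloheptane methyl ester: as 18 with Ca–H and Cb–H cis to each other and trans to H-3 | COc1ccc([C@H]2c3c(OC)cc(OC)cc3[C@H]3c4c(cc(OC)cc4[C@H]2c2cc(C(=O)OC)ccc2OC)O[C@@H]3c2ccc(OC)cc2)cc1 | intermediate
20 | (2S,3S,CaS,CbS)-benzylic alcohol: as 19 with CH2OH in place of CO2CH3 | COc1ccc([C@H]2c3c(OC)cc(OC)cc3[C@H]3c4c(cc(OC)cc4[C@H]2c2cc(CO)ccc2OC)O[C@@H]3c2ccc(OC)cc2)cc1 | intermediate
21 | (2S,3S,CaS,CbS)-aldehyde: as 19 with CHO in place of CO2CH3 | COc1ccc([C@H]2c3c(OC)cc(OC)cc3[C@H]3c4c(cc(OC)cc4[C@H]2c2cc(C=O)ccc2OC)O[C@@H]3c2ccc(OC)cc2)cc1 | intermediate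
22 | (2S,3S,CaS,CbS)-core styrene: as 19 with CH=CH2 in place of CO2CH3 | COc1ccc([C@H]2c3c(OC)cc(OC)cc3[C@H]3c4c(cc(OC)cc4[C@H]2c2cc(C=C)ccc2OC)O[C@@H]3c2ccc(OC)cc2)cc1 | intermediate
23 | decamethyl ether of the target: E-stilbene joining the 5-position of the 2-methoxyphenyl ring on Cb to C4 of a second (2S,3S)-3-(3,5-dimethoxyphenyl)-6-methoxy-2-(4-methoxyphenyl)-2,3-dihydrobenzofuran | COc1ccc([C@H]2c3c(OC)cc(OC)cc3[C@H]3c4c(cc(OC)cc4[C@H]2c2cc(/C=C/c4cc(OC)cc5c4[C@H](c4cc(OC)cc(OC)c4)[C@@H](c4ccc(OC)cc4)O5)ccc2OC)O[C@@H]3c2ccc(OC)cc2)cc1 | intermediate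
24 | CNP0266373.2, the decaphenol: core (2S,3S,CaS,CbS), pendant dihydrobenzofuran (2S,3S), E-stilbene | Oc1ccc([C@H]2c3c(O)cc(O)cc3[C@H]3c4c(cc(O)cc4[C@H]2c2cc(/C=C/c4cc(O)cc5c4[C@H](c4cc(O)cc(O)c4)[C@@H](c4ccc(O)cc4)O5)ccc2O)O[C@@H]3c2ccc(O)cc2)cc1 | target

**Count**

Total steps: 16. Longest linear sequence: 16 steps (1 and 2 to 24); bromide 12 is drawn from this one sequence twice, in steps 8 and 15.

**Steps most likely to fail**

Step 10 (McMurry closure). The two hindered ketyl centres may fail to combine, so that plain reduction of the ketones to carbinols, arrest at the pinacol stage or coupling between molecules takes over. The fallback sets out from 12 and comes back at 18, closing the ring through the other bond of Ca, the one to the resorcinol ring. Palladium-catalysed α-arylation of 4′-methoxyacetophenone with methyl 3-bromo-4-methoxybenzoate (Pd2(dba)3, Xantphos, K3PO4, toluene, 80 °C) should give the deoxybenzoin methyl 4-methoxy-3-[2-(4-methoxyphenyl)-2-oxoethyl]benzoate F1. A second α-arylation, of F1 with bromide 12 (Pd(OAc)2, P(t-Bu)3·HBF4, K3PO4, toluene, 100 °C), should give the triarylethanone methyl 3-{1-[(2S,3S)-3-(3,5-dimethoxyphenyl)-6-methoxy-2-(4-methoxyphenyl)-2,3-dihydrobenzofuran-4-yl]-2-(4-methoxyphenyl)-2-oxoethyl}-4-methoxybenzoate F2, as both epimers at the new methine, which is of no consequence. Acid (catalytic Bi(OTf)3 or TfOH, 1,2-dichloroethane, 60 °C) should then bring about cyclodehydration. The activated ketone carbon (the future Ca) is attacked by the free ortho carbon of the dimethoxyphenyl ring on C3 (intramolecular Friedel–Crafts hydroxyalkylation), and water is lost toward the only β-hydrogen, on Cb, to give 18. The electrophilic carbon is two bonds from C4, so only the seven-membered ring can close, and no cation is placed on the carbon attached to C4.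

Step 11 (hydrogenation). The fully aryl-substituted ring alkene may not reach the metal surface, so that hydrogenolysis of the benzylic C2–O bond, or no reaction at all, comes before saturation; hydrogen may also be delivered in part to the face syn to H-3. The fallback sets out from 18 and comes back at 19: radical hydrogenation by stepwise hydrogen-atom transfer (Mn(dpm)3 cat., PhSiH3, t-BuOOH, i-PrOH, rt). It needs no contact with a surface and leaves benzylic ethers alone. Each hydrogen atom is expected to arrive on the open face anti to H-3, although the two centres are then set in two separate events. No compound outside the list is formed (F0).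

Step 9 (carbonylative coupling). Oxidative addition at the bromide next to the C3 substituent may be slow, and direct aryl–aryl coupling or protodeboronation may outrun CO insertion. The fallback sets out from 12 and comes back at 16; it reverses the order of the two acylations and uses no carbonylation. Bromine–lithium exchange on 12 (n-BuLi, THF, −78 °C) should give the aryllithium [(2S,3S)-3-(3,5-dimethoxyphenyl)-6-methoxy-2-(4-methoxyphenyl)-2,3-dihydrobenzofuran-4-yl]lithium F3. Addition of F3 to methyl 3-formyl-4-methoxybenzoate at −78 °C (the aldehyde reacts far faster than the ester; NH4Cl quench) should give the carbinol methyl 3-{[(2S,3S)-3-(3,5-dimethoxyphenyl)-6-methoxy-2-(4-methoxyphenyl)-2,3-dihydrobenzofuran-4-yl](hydroxy)methyl}-4-methoxybenzoate F4, as both epimers. Dess–Martin oxidation should give the ketone methyl 3-[(2S,3S)-3-(3,5-dimethoxyphenyl)-6-methoxy-2-(4-methoxyphenyl)-2,3-dihydrobenzofuran-4-carbonyl]-4-methoxybenzoate F5. Friedel–Crafts acylation of F5 with 13 (SnCl4, CH2Cl2, −40 to 0 °C) then gives 16, with the benzofuran ring now deactivated by its C4 acyl group.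

**Further compounds**

F1 | step 10 | methyl 4-methoxy-3-[2-(4-methoxyphenyl)-2-oxoethyl]benzoate | COC(=O)c1ccc(OC)c(CC(=O)c2ccc(OC)cc2)c1
F2 | step 10 | methyl 3-{1-[(2S,3S)-3-(3,5-dimethoxyphenyl)-6-methoxy-2-(4-methoxyphenyl)-2,3-dihydrobenzofuran-4-yl]-2-(4-methoxyphenyl)-2-oxoethyl}-4-methoxybenzoate (both epimers at the methine) | COC(=O)c1ccc(OC)c(c1)C(C(=O)c1ccc(OC)cc1)c1cc(OC)cc2c1[C@H](c1cc(OC)cc(OC)c1)[C@@H](c1ccc(OC)cc1)O2
F0 | step 11 | none | none
F3 | step 9 | [(2S,3S)-3-(3,5-dimethoxyphenyl)-6-methoxy-2-(4-methoxyphenyl)-2,3-dihydrobenzofuran-4-yl]lithium | [Li]c1cc(OC)cc2c1[C@H](c1cc(OC)cc(OC)c1)[C@@H](c1ccc(OC)cc1)O2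
F4 | step 9 | methyl 3-{[(2S,3S)-3-(3,5-dimethoxyphenyl)-6-methoxy-2-(4-methoxyphenyl)-2,3-dihydrobenzofuran-4-yl](hydroxy)methyl}-4-methoxybenzoate (both carbinol epimers) | COC(=O)c1ccc(OC)c(c1)C(O)c1cc(OC)cc2c1[C@H](c1cc(OC)cc(OC)c1)[C@@H](c1ccc(OC)cc1)O2
F5 | step 9 | methyl 3-[(2S,3S)-3-(3,5-dimethoxyphenyl)-6-methoxy-2-(4-methoxyphenyl)-2,3-dihydrobenzofuran-4-carbonyl]-4-methoxybenzoate | COC(=O)c1ccc(OC)c(c1)C(=O)c1cc(OC)cc2c1[C@H](c1cc(OC)cc(OC)c1)[C@@H](c1ccc(OC)cc1)O2
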